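## Retrosynthetic overview

1. Target 18 ⇐ cross-metathesis of vinyl ketone 16 with 2-methylbut-3-en-2-ol; 16 ⇐ ester/Weinreb amide 14 by one-pot vinyl addition and ester reduction.
2. The only ring, the oxepane, is closed in step 7 by 7-endo opening of the (6R,7R)-epoxide 13 (new C7–O bond, inversion); 13 ⇐ Shi epoxidation of (E)-alkene 12.
3. The exocyclic alkene geometry is fixed before ring closure: 12 ⇐ (E)-enol triflate 11 by stereoretentive Stille hydroxymethylation.
4. C11 ⇐ new carbene-catalysed redox amidation with enantioselective protonation of enal 8; 8 ⇐ cross-metathesis of 6 with methacrolein.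
5. 6 ⇐ β-keto ester 4 ⇐ geranyl bromide + methyl acetoacetate dianion (C-numbers below are those of the dodecanoate chain of 4).

Assumption: commercial (E)-geranyl bromide is used, and the triazolium antipode in step 4 is the one that gives 11S (the sense of induction is to be established on a model enal).

## Route

**Step 1**
Reactants: 1 geranyl bromide; 2 methyl acetoacetate
Product: 4 methyl (6E)-7,11-dimethyl-3-oxododeca-6,10-dienoate, via dianion 3 (not isolated)
Conditions: NaH, THF, 0 °C; n-BuLi, 0 °C; then 1, 0 °C to rt; aq. HCl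
Reagents that add atoms: none
Why: Weiler dianion alkylation, in which the γ-carbanion of 3 displaces the primary allylic bromide by SN2 without allylic transposition, so the (E)-alkene of 1 is carried over and no stereocentre is formed.

**Step 2**
Reactants: 4 methyl (6E)-7,11-dimethyl-3-oxododeca-6,10-dienoate
Product: 6 methyl (2E,6E)-7,11-dimethyl-3-{[(trifluoromethyl)sulfonyl]oxy}dodeca-2,6,10-trienoate, via ammonium enolate 5 (not isolated)
Conditions: Tf2O, aq. Me4NOH, toluene, 5 °C
Reagents that add atoms: trifluoromethanesulfonic anhydride (Tf2O), O=S(=O)(OS(=O)(=O)C(F)(F)F)C(F)(F)F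
Why: Stereoselective enol triflation of a β-keto ester, in which the non-chelated tetramethylammonium enolate 5 is O-sulfonylated in its dipole-minimised form to give the (E)-triflate (OTf trans to CO2Me, C4 cis to C1).

**Step 3**
Reactants: 6 methyl (2E,6E)-7,11-dimethyl-3-{[(trifluoromethyl)sulfonyl]oxy}dodeca-2,6,10-trienoate; 7 methacrolein
Product: 8 methyl (2E,6E,10E)-7,11-dimethyl-12-oxo-3-{[(trifluoromethyl)sulfonyl]oxy}dodeca-2,6,10-trienoate
Conditions: 7 (10 equiv), second-generation Hoveyda–Grubbs catalyst (5 mol%), CH2Cl2, 40 °C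
Reagents that add atoms: none
Why: Olefin cross-metathesis, in which only the terminal isopropylidene group is accessible to the ruthenium carbene (the internal trisubstituted alkene and the enol triflate are inert) and the (E)-2-methyl enal forms under thermodynamic control.

**Step 4**
Reactants: 8 methyl (2E,6E,10E)-7,11-dimethyl-12-oxo-3-{[(trifluoromethyl)sulfonyl]oxy}dodeca-2,6,10-trienoate
Product: 11 methyl (2E,6E,11S)-12-[methoxy(methyl)amino]-7,11-dimethyl-12-oxo-3-{[(trifluoromethyl)sulfonyl]oxy}dodeca-2,6-dienoate, via acyl azolium 9 (not isolated), via OAt ester 10 (not isolated)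
Conditions: cis-2-(pentafluorophenyl)-5a,10b-dihydro-4H,6H-indeno[2,1-b][1,2,4]triazolo[4,3-d][1,4]oxazin-2-ium tetrafluoroborate (10 mol%, of the handedness that gives 11S), HOAt (20 mol%), MeNHOMe·HCl (1.5 equiv), i-Pr2NEt (1.6 equiv), 4 Å MS, toluene, 23 °C
Reagents that add atoms: N,O-dimethylhydroxylamine hydrochloride, CNOC.Cl
Why: Proposed new method: carbene-catalysed internal redox amidation in which, after addition of the carbene to the aldehyde and β-protonation at C10, the catalyst-bound enol (held in one geometry by allylic strain between the α-methyl group and the triazolium) is protonated at C11 on the face left open by the indane wall, which sets 11S and gives acyl azolium 9, trapped by HOAt as ester 10 and by the amine as 11 before it can epimerise; the closest known reaction type is the carbene-catalysed redox amidation or esterification of α-fluoro and α-chloro aldehydes and enals with enantioselective α-protonation, which has not been shown for an α-methyl β-alkyl enal.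

**Step 5**
Reactants: 11 methyl (2E,6E,11S)-12-[methoxy(methyl)amino]-7,11-dimethyl-12-oxo-3-{[(trifluoromethyl)sulfonyl]oxy}dodeca-2,6-dienoate
Product: 12 methyl (2E,6E,11S)-3-(hydroxymethyl)-12-[methoxy(methyl)amino]-7,11-dimethyl-12-oxododeca-2,6-dienoate
Conditions: Bu3SnCH2OH (1.5 equiv), Pd(PPh3)4 (5 mol%), LiCl (3 equiv), 1,4-dioxane, 90 °C
Reagents that add atoms: (tributylstannyl)methanol, CCCC[Sn](CCCC)(CCCC)CO
Why: Stille hydroxymethylation of a vinyl triflate, which proceeds with retention so that CH2OH ends trans to CO2Me (2E); any (Z)-isomer lactonises to a butenolide and is removed, and the neutral conditions leave C11 untouched.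

**Step 6**
Reactants: 12 methyl (2E,6E,11S)-3-(hydroxymethyl)-12-[methoxy(methyl)amino]-7,11-dimethyl-12-oxododeca-2,6-dienoate
Product: 13 methyl (2E)-3-(hydroxymethyl)-5-{(2R,3R)-3-[(4S)-5-[methoxy(methyl)amino]-4-methyl-5-oxopentyl]-3-methyloxiran-2-yl}pent-2-enoate
Conditions: D-fructose-derived Shi ketone (30 mol%), Oxone (2KHSO5·KHSO4·K2SO4), K2CO3, Bu4NHSO4, aq. Na2B4O7/EDTA buffer, MeCN–CH2(OMe)2, 0 °C
Reagents that add atoms: Oxone (potassium peroxymonosulfate, KHSO5), [K+].[O-]S(=O)(=O)OO
Why: Shi asymmetric epoxidation, in which the chiral dioxirane attacks the electron-rich (E)-trisubstituted C6=C7 alkene through a spiro transition state on the face that gives the (6R,7R)-epoxide (the same facial sense as (R,R)-stilbene oxide and (R,R)-1-phenylcyclohexene oxide), while the electron-poor enoate alkene does not react and the remote C11 centre is unaffected.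

**Step 7**
Reactants: 13 methyl (2E)-3-(hydroxymethyl)-5-{(2R,3R)-3-[(4S)-5-[methoxy(methyl)amino]-4-methyl-5-oxopentyl]-3-methyloxiran-2-yl}pent-2-enoate
Product: 14 methyl (2E)-2-{(6R,7S)-6-hydroxy-7-[(4S)-5-[methoxy(methyl)amino]-4-methyl-5-oxopentyl]-7-methyloxepan-3-ylidene}acetate
Conditions: CSA (10 mol%), CH2Cl2, −20 to 0 °C
Reagents that add atoms: none
Why: Acid-catalysed 7-endo epoxide-opening etherification, in which protonation polarises the tertiary C7–O bond and the allylic hydroxyl attacks C7 with inversion (oxepane C2 becomes S) while C6–O is retained (oxepane C3 is R); the preset (E)-alkene carries the exocyclic geometry into the ring.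

**Step 8**
Reactants: 14 methyl (2E)-2-{(6R,7S)-6-hydroxy-7-[(4S)-5-[methoxy(methyl)amino]-4-methyl-5-oxopentyl]-7-methyloxepan-3-ylidene}acetate
Product: 16 (4S)-7-[(2S,3R,6E)-3-hydroxy-6-(2-hydroxyethylidene)-2-methyloxepan-2-yl]-4-methylhept-1-en-3-one, via magnesium chelate 15 (not isolated)
Conditions: CH2=CHMgBr (3.5 equiv), THF, −78 to −20 °C; then i-Bu2AlH (4 equiv), −78 °C; inverse quench into cold 1 M HCl
Reagents that add atoms: vinylmagnesium bromide (CH2=CHMgBr), C=C[Mg]Br
Why: Weinreb ketone synthesis with in situ protection, in which the Grignard reagent adds once to the N-methoxy-N-methylamide to give the stable chelate 15 that masks the ketone while i-Bu2AlH reduces the conjugated ester to the allylic alcohol, and the acidic quench releases the vinyl ketone without enolising C11.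

**Step 9**
Reactants: 16 (4S)-7-[(2S,3R,6E)-3-hydroxy-6-(2-hydroxyethylidene)-2-methyloxepan-2-yl]-4-methylhept-1-en-3-one; 17 2-methylbut-3-en-2-ol
Product: 18 (3E,6S)-2-hydroxy-9-[(2S,3R,6E)-3-hydroxy-6-(2-hydroxyethylidene)-2-methyloxepan-2-yl]-2,6-dimethylnon-3-en-5-one
Conditions: 17 (5 equiv), second-generation Hoveyda–Grubbs catalyst (5 mol%), CH2Cl2, 40 °C
Reagents that add atoms: none
Why: Olefin cross-metathesis of a vinyl ketone with a tertiary allylic alcohol, which gives the (E)-enone under thermodynamic control; the trisubstituted exocyclic alkene is inert and free hydroxyls are tolerated.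

## Compound list

1 | geranyl bromide, (2E)-1-bromo-3,7-dimethylocta-2,6-diene | CC(C)=CCC/C(C)=C/CBr | starting material
2 | methyl acetoacetate | COC(=O)CC(C)=O | starting material
3 | sodium lithium dianion of 2 (1-methoxybuta-1,3-diene-1,3-diolate) | [Li+].[Na+].C=C([O-])C=C([O-])OC | intermediate
4 | methyl (6E)-7,11-dimethyl-3-oxododeca-6,10-dienoate | COC(=O)CC(=O)CC/C=C(\C)CCC=C(C)C | intermediate
5 | tetramethylammonium (E)-enolate of 4 | C[N+](C)(C)C.COC(=O)/C=C(/[O-])CC/C=C(\C)CCC=C(C)C | intermediate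
6 | methyl (2E,6E)-7,11-dimethyl-3-{[(trifluoromethyl)sulfonyl]oxy}dodeca-2,6,10-trienoate | COC(=O)/C=C(/OS(=O)(=O)C(F)(F)F)CC/C=C(\C)CCC=C(C)C | intermediate
7 | methacrolein (2-methylprop-2-enal) | CC(=C)C=O | starting material
8 | methyl (2E,6E,10E)-7,11-dimethyl-12-oxo-3-{[(trifluoromethyl)sulfonyl]oxy}dodeca-2,6,10-trienoate | COC(=O)/C=C(/OS(=O)(=O)C(F)(F)F)CC/C=C(\C)CC/C=C(\C)C=O | intermediate
9 | (2S)-acyl azolium: the cis-fused triazolium cation of step 4 carrying the (2S,6E,10E)-12-methoxy-2,6-dimethyl-12-oxo-10-(triflyloxy)dodeca-6,10-dienoyl group on its carbene carbon, tetrafluoroborate (the structure does not show the hand of the catalyst) | COC(=O)/C=C(/OS(=O)(=O)C(F)(F)F)CC/C=C(\C)CCC[C@H](C)C(=O)c1n2c(n[n+]1-c1c(F)c(F)c(F)c(F)c1F)COC1Cc3ccccc3C12.F[B-](F)(F)F | intermediate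
10 | 7-azabenzotriazol-1-yl (2S,6E,10E)-12-methoxy-2,6-dimethyl-12-oxo-10-{[(trifluoromethyl)sulfonyl]oxy}dodeca-6,10-dienoate (OAt ester) | COC(=O)/C=C(/OS(=O)(=O)C(F)(F)F)CC/C=C(\C)CCC[C@H](C)C(=O)On1nnc2cccnc12 | intermediate
11 | methyl (2E,6E,11S)-12-[methoxy(methyl)amino]-7,11-dimethyl-12-oxo-3-{[(trifluoromethyl)sulfonyl]oxy}dodeca-2,6-dienoate | COC(=O)/C=C(/OS(=O)(=O)C(F)(F)F)CC/C=C(\C)CCC[C@H](C)C(=O)N(C)OC | intermediate
12 | methyl (2E,6E,11S)-3-(hydroxymethyl)-12-[methoxy(methyl)amino]-7,11-dimethyl-12-oxododeca-2,6-dienoate | COC(=O)/C=C(/CO)CC/C=C(\C)CCC[C@H](C)C(=O)N(C)OC | intermediate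
13 | methyl (2E)-3-(hydroxymethyl)-5-{(2R,3R)-3-[(4S)-5-[methoxy(methyl)amino]-4-methyl-5-oxopentyl]-3-methyloxiran-2-yl}pent-2-enoate | COC(=O)/C=C(/CO)CC[C@H]1O[C@]1(C)CCC[C@H](C)C(=O)N(C)OC | intermediate
14 | methyl (2E)-2-{(6R,7S)-6-hydroxy-7-[(4S)-5-[methoxy(methyl)amino]-4-methyl-5-oxopentyl]-7-methyloxepan-3-ylidene}acetate | CON(C)C(=O)[C@@H](C)CCC[C@]1(C)OC/C(=C/C(=O)OC)CC[C@H]1O | intermediate
15 | bis(bromomagnesium) alkoxide of the tetrahedral vinyl adduct of 14 (N-methoxy-N-methyl hemiaminal, carbinol carbon unassigned) | C=CC(O[Mg]Br)(N(C)OC)[C@@H](C)CCC[C@]1(C)OC/C(=C/C(=O)OC)CC[C@H]1O[Mg]Br | intermediate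
16 | (4S)-7-[(2S,3R,6E)-3-hydroxy-6-(2-hydroxyethylidene)-2-methyloxepan-2-yl]-4-methylhept-1-en-3-one | C=CC(=O)[C@@H](C)CCC[C@]1(C)OC/C(=C/CO)CC[C@H]1O | intermediate
17 | 2-methylbut-3-en-2-ol | C=CC(C)(C)O | starting material
18 | (3E,6S)-2-hydroxy-9-[(2S,3R,6E)-3-hydroxy-6-(2-hydroxyethylidene)-2-methyloxepan-2-yl]-2,6-dimethylnon-3-en-5-one (CNP0270237.2) | C[C@@H](CCC[C@]1(C)OC/C(=C/CO)CC[C@H]1O)C(=O)/C=C/C(C)(C)O | target

## Step count and risks

Total steps: 9. Longest linear sequence: 9.

The three steps most likely to fail are steps 4, 7 and 8.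

**Step 4 (new carbene-catalysed protonation; low ee or poor turnover with the α-branched enal).** The fallback sets out from 8 and comes back at 11. Pinnick oxidation (NaClO2, NaH2PO4, 2-methylbut-2-ene, t-BuOH/H2O) gives the (2E)-2-methyl-2-enoic acid F1. Carboxylate-directed asymmetric hydrogenation with Ru(OAc)2[(S)-H8-BINAP] (H2, MeOH) reduces only the alkene next to the carboxyl group and gives the (2S)-acid F2, in the same sense as tiglic acid to (S)-2-methylbutanoic acid. Coupling with MeNHOMe·HCl (EDC·HCl, HOBt, i-Pr2NEt) then gives 11.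

**Step 7 (6-exo attack at C6 could compete with the wanted 7-endo attack at C7).** The fallback sets out from 13 and comes back at 14, and replaces the epoxide-opening etherification by a Williamson ring closure from the tertiary alkoxide. The primary hydroxyl is converted (MsCl, 2,4,6-collidine) into the allylic mesylate F3 and then (LiCl, DMF) into the allylic chloride F4. Dilute HClO4 in THF/H2O opens the epoxide with water at the tertiary carbon with inversion to give the (6R,7S)-diol F5. MOMCl/i-Pr2NEt protects only the secondary hydroxyl to give the MOM ether F6. NaH in THF then closes the ring by 7-exo-tet displacement of chloride by the tertiary alkoxide to give the oxepane MOM ether F7; the six-membered alternative is blocked and MOM does not migrate. HCl in MeOH removes the MOM group and gives 14.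

**Step 8 (the Grignard reagent may also attack the conjugated ester, or the chelate may not survive the reduction).** The fallback sets out from 14 and comes back at 18, replacing steps 8 and 9. Excess i-Bu2AlH (THF, −78 °C) reduces the ester to the alcohol and the Weinreb amide to the aldehyde, giving the hydroxy aldehyde F8. Addition of the dianion of 2-methylbut-3-yn-2-ol (n-BuLi, THF, −78 °C) gives the propargylic diol F9 as a mixture at the new carbinol, which does not matter. Ruthenium-catalysed redox isomerisation of the secondary propargylic alcohol ((indenyl)RuCl(PPh3)2, In(OTf)3, CSA, THF, 65 °C) gives the (E)-enone 18 directly.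

## Further compounds

F1 | step 4 | (2E,6E,10E)-12-methoxy-2,6-dimethyl-12-oxo-10-{[(trifluoromethyl)sulfonyl]oxy}dodeca-2,6,10-trienoic acid | COC(=O)/C=C(/OS(=O)(=O)C(F)(F)F)CC/C=C(\C)CC/C=C(\C)C(=O)O
F2 | step 4 | (2S,6E,10E)-12-methoxy-2,6-dimethyl-12-oxo-10-{[(trifluoromethyl)sulfonyl]oxy}dodeca-6,10-dienoic acid | COC(=O)/C=C(/OS(=O)(=O)C(F)(F)F)CC/C=C(\C)CCC[C@H](C)C(=O)O
F3 | step 7 | methyl (2E)-3-{[(methylsulfonyl)oxy]methyl}-5-{(2R,3R)-3-[(4S)-5-[methoxy(methyl)amino]-4-methyl-5-oxopentyl]-3-methyloxiran-2-yl}pent-2-enoate | COC(=O)/C=C(/COS(C)(=O)=O)CC[C@H]1O[C@]1(C)CCC[C@H](C)C(=O)N(C)OC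
F4 | step 7 | methyl (2E)-3-(chloromethyl)-5-{(2R,3R)-3-[(4S)-5-[methoxy(methyl)amino]-4-methyl-5-oxopentyl]-3-methyloxiran-2-yl}pent-2-enoate | COC(=O)/C=C(/CCl)CC[C@H]1O[C@]1(C)CCC[C@H](C)C(=O)N(C)OC
F5 | step 7 | methyl (2E,6R,7S,11S)-3-(chloromethyl)-6,7-dihydroxy-12-[methoxy(methyl)amino]-7,11-dimethyl-12-oxododec-2-enoate | CON(C)C(=O)[C@@H](C)CCC[C@](C)(O)[C@H](O)CC/C(CCl)=C\C(=O)OC
F6 | step 7 | methyl (2E,6R,7S,11S)-3-(chloromethyl)-7-hydroxy-12-[methoxy(methyl)amino]-6-(methoxymethoxy)-7,11-dimethyl-12-oxododec-2-enoate | CON(C)C(=O)[C@@H](C)CCC[C@](C)(O)[C@H](OCOC)CC/C(CCl)=C\C(=O)OC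
F7 | step 7 | methyl (2E)-2-{(6R,7S)-7-[(4S)-5-[methoxy(methyl)amino]-4-methyl-5-oxopentyl]-6-(methoxymethoxy)-7-methyloxepan-3-ylidene}acetate | CON(C)C(=O)[C@@H](C)CCC[C@]1(C)OC/C(=C/C(=O)OC)CC[C@H]1OCOC
F8 | step 8 | (2S)-5-[(2S,3R,6E)-3-hydroxy-6-(2-hydroxyethylidene)-2-methyloxepan-2-yl]-2-methylpentanal | O=C[C@@H](C)CCC[C@]1(C)OC/C(=C/CO)CC[C@H]1O
F9 | step 8 | (6S)-9-[(2S,3R,6E)-3-hydroxy-6-(2-hydroxyethylidene)-2-methyloxepan-2-yl]-2,6-dimethylnon-3-yne-2,5-diol (C5 epimers) | CC(C)(O)C#CC(O)[C@@H](C)CCC[C@]1(C)OC/C(=C/CO)CC[C@H]1O
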